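**Plan**

Numbering used below: ring A = O–C3(=O)–C2=C1–C10(CH3)–C5–C4(CH3)2; ring B = C5–C6–C7–C8–C9–C10; cage = C11 (on C9), C12 (ketone), C13 (C–CH3), C14H2 (C13–C8 bridge), C15H2, C16H, C17 (quaternary), C18 (=CH2), with the γ-lactone C16–C(=O)–O–CH2–C17.
Retrosynthesis: put a helper ketone back at C7; cut C13–C15 and C8–C17 (two Michael closures); cut C9–C11 and C8–C14 (Diels–Alder); cut O–C4 (Baeyer–Villiger); cut C1–C10 and C8–C9 together (radical bicyclisation of an acyclic chloro keto ester ynone).
Enabling feature: C10 is a methyl-bearing quaternary carbon 1,3 to C8 and β to the ring-A carbonyl. An isopropenyl group (C9=C10) on C5 therefore sits between an electrophilic radical site (C8, α to the C7 ketone) and a radical acceptor (C1≡C2–C3=O), and polarity alternation closes ring B and then ring A at C1–C10.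
Forward: lactone 6 → acyclic ynone 13 → rings B and A (14) → ring-A lactone (15) → cyclohexanone C8/C9/C11–C14 (30) → cyclopentane and last cage ring (33) → removal of the C7 oxygen (35).
Stereochemistry: C5 from a rhodium-catalysed asymmetric conjugate addition; C10 from the chair-like cascade (trans A/B); C9 and C8 from addition anti to the axial C10 methyl and the tether from C11; C11, C13, C16 and C17 are fixed by the cage.

Key step: step 9

Remark on the chemistry: the target has H9 syn to the C10 methyl with trans A/B and trans B/cage fusions, so ring B must end as a boat; the cage is therefore built onto a preformed trans-decalin from its α face. Formaldehyde is used as paraformaldehyde.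

**Route**

Step 1
Reactants: 1 2,2-dimethylbut-3-en-1-ol; 2 acryloyl chloride
Product: 3 2,2-dimethylbut-3-en-1-yl prop-2-enoate
Conditions: Et3N, DMAP (cat.), CH2Cl2, 0 °C to rt
Reagents that add atoms: none
Why: O-acylation of a primary alcohol by an acid chloride; no stereocenter is formed.

Step 2
Reactants: 3 2,2-dimethylbut-3-en-1-yl prop-2-enoate
Product: 4 5,5-dimethyl-5,6-dihydro-2H-pyran-2-one
Conditions: second-generation Grubbs catalyst (5 mol %), CH2Cl2 (0.01 M), 40 °C
Reagents that add atoms: none
Why: ring-closing metathesis of an acrylate with a terminal alkene to a six-membered unsaturated lactone, driven by loss of ethylene.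

Step 3
Reactants: 4 5,5-dimethyl-5,6-dihydro-2H-pyran-2-one; 5 isopropenylboronic acid pinacol ester
Product: 6 (4R)-5,5-dimethyl-4-(prop-1-en-2-yl)oxan-2-one
Conditions: [RhCl(cod)]2 (3 mol %), (R)-BINAP (7 mol %; the antipode that delivers the 4R lactone, to be confirmed on the first run), KOH (aq), dioxane/H2O 10:1, 60 °C
Reagents that add atoms: none
Why: Hayashi–Miyaura rhodium-catalysed asymmetric 1,4-addition of an alkenylboron reagent to a cyclic enoate; the chiral ligand sets the future C5.

Step 4
Reactants: 6 (4R)-5,5-dimethyl-4-(prop-1-en-2-yl)oxan-2-one; 7 2-(trimethylsilyl)ethyl acetate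
Product: 8 2-(trimethylsilyl)ethyl (5R)-7-hydroxy-6,6-dimethyl-3-oxo-5-(prop-1-en-2-yl)heptanoate
Conditions: LiN(i-Pr)2 (2.2 equiv), 7, THF, −78 °C; then 6, −78 to −20 °C; aq NH4Cl
Reagents that add atoms: none
Why: crossed Claisen condensation in which the lithium ester enolate opens the lactone to a δ-hydroxy β-keto ester (in equilibrium with its cyclic hemiketal); C5 is untouched.

Step 5
Reactants: 8 2-(trimethylsilyl)ethyl (5R)-7-hydroxy-6,6-dimethyl-3-oxo-5-(prop-1-en-2-yl)heptanoate
Product: 9 2-(trimethylsilyl)ethyl (5R)-6,6-dimethyl-3,7-dioxo-5-(prop-1-en-2-yl)heptanoate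
Conditions: TEMPO (10 mol %), PhI(OAc)2 (1.2 equiv), CH2Cl2, rt
Reagents that add atoms: none
Why: oxoammonium (TEMPO) oxidation of the primary alcohol, drained from the hemiketal equilibrium, to an aldehyde whose α-carbon is quaternary and cannot epimerise.

Step 6
Reactants: 9 2-(trimethylsilyl)ethyl (5R)-6,6-dimethyl-3,7-dioxo-5-(prop-1-en-2-yl)heptanoate; 10 ethynylmagnesium bromide
Product: 11 2-(trimethylsilyl)ethyl (5R)-7-hydroxy-6,6-dimethyl-3-oxo-5-(prop-1-en-2-yl)non-8-ynoate (C7 epimers)
Conditions: 10 (2.3 equiv), THF, −78 to −20 °C; aq NH4Cl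
Reagents that add atoms: none
Why: Grignard 1,2-addition to the aldehyde while the first equivalent holds the β-keto ester as its magnesium enolate; the new carbinol center is oxidised away in step 8.

Step 7
Reactants: 11 2-(trimethylsilyl)ethyl (5R)-7-hydroxy-6,6-dimethyl-3-oxo-5-(prop-1-en-2-yl)non-8-ynoate
Product: 12 2-(trimethylsilyl)ethyl (5R)-2-chloro-7-hydroxy-6,6-dimethyl-3-oxo-5-(prop-1-en-2-yl)non-8-ynoate (C2 and C7 epimers)
Conditions: N-chlorosuccinimide (1.05 equiv), Et3N (10 mol %), CH2Cl2, 0 °C
Reagents that add atoms: N-chlorosuccinimide, O=C1CCC(=O)N1Cl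
Why: electrophilic α-chlorination of the β-keto ester through its enol; the chlorine blocks over-oxidation in step 9, makes the ketone non-enolisable for step 10 and is the leaving group in step 18, so its configuration is irrelevant.

Step 8
Reactants: 12 2-(trimethylsilyl)ethyl (5R)-2-chloro-7-hydroxy-6,6-dimethyl-3-oxo-5-(prop-1-en-2-yl)non-8-ynoate
Product: 13 2-(trimethylsilyl)ethyl (5R)-2-chloro-6,6-dimethyl-3,7-dioxo-5-(prop-1-en-2-yl)non-8-ynoate (C2 epimers)
Conditions: MnO2 (activated, 15 equiv), CH2Cl2, rt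
Reagents that add atoms: none
Why: selective oxidation of a propargylic alcohol to the ynone by activated MnO2.

Step 9
Reactants: 13 2-(trimethylsilyl)ethyl (5R)-2-chloro-6,6-dimethyl-3,7-dioxo-5-(prop-1-en-2-yl)non-8-ynoate
Product: 14 2-(trimethylsilyl)ethyl 2-chloro-5,5,8a-trimethyl-3,6-dioxo-1,2,3,4,4a,5,6,8a-octahydronaphthalene-2-carboxylate (rings B and A; trans fusion with H5 anti to the C10 methyl; C8 epimers)
Conditions: Mn(OAc)3·2H2O (2.2 equiv), degassed EtOH (5 mM), 40 °C
Reagents that add atoms: none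
Why: Proposed new method: the manganese enolate of the α-chloro-β-keto ester loses divalent manganese to give the electrophilic C8 radical, which adds 6-endo-trig to the electron-rich CH2 terminus (C9) of the isopropenyl group and closes ring B; the nucleophilic tertiary C10 radical then adds 6-endo-dig to the electron-poor terminal carbon C1 of the ynone, closing ring A at C1–C10, and the α-keto vinyl radical at C2 takes a hydrogen atom from ethanol to give the ring-A enone directly. The closest known reaction type is the Snider oxidative free-radical polycyclisation of unsaturated β-keto esters with Mn(OAc)3, combined with Giese addition of tertiary radicals to ynones; new here are the direction of the cascade (ring B before ring A) and the ynone terminus. Both closures are endo: 6-endo-trig beats 5-exo because C10 is fully substituted and the ketone lies inside the forming ring, and 6-endo-dig is favoured because the carbonyl polarises the alkyne toward attack at its terminus. C10 is set in the second closure through a chair-like transition state with the C5 substituents equatorial, so the C1–C10 bond forms trans to C4 (trans A/B, methyl axial) under control of the C5 stereocenter; C8 forms as a mixture and is erased in step 18. The step needs each radical to meet an acceptor of matching polarity, which the substrate provides, together with high dilution and the absence of Cu(OAc)2 so that the tertiary radical cyclises instead of being oxidised; the chlorine at C8 stops further oxidation of the product.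

Step 10
Reactants: 14 2-(trimethylsilyl)ethyl 2-chloro-5,5,8a-trimethyl-3,6-dioxo-1,2,3,4,4a,5,6,8a-octahydronaphthalene-2-carboxylate
Product: 15 2-(trimethylsilyl)ethyl 7-chloro-1,1,5a-trimethyl-3,8-dioxo-1,3,5a,6,7,8,9,9a-octahydro-2-benzoxepine-7-carboxylate (trans-fused; C8 epimers)
Conditions: mCPBA (3 equiv), NaHCO3, CH2Cl2, rt, dark
Reagents that add atoms: 3-chloroperbenzoic acid (mCPBA), O=C(OO)c1cccc(Cl)c1
Why: Baeyer–Villiger oxidation of the ring-A enone in which the fully substituted C4 migrates in preference to the vinyl carbon C2 and gives the α,β-unsaturated ε-lactone, while the non-enolisable, electron-poor chloro keto ester ketone at C7 stays untouched; migration is with retention and no stereocenter is affected.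

Step 11
Reactants: 16 tetronic acid; 17 formaldehyde; 18 thiophenol
Product: 19 4-hydroxy-3-[(phenylsulfanyl)methyl]furan-2(5H)-one
Conditions: paraformaldehyde, piperidine (10 mol %), AcOH (10 mol %), EtOH, rt
Reagents that add atoms: none
Why: Knoevenagel condensation of the cyclic 1,3-dicarbonyl with formaldehyde followed by thia-Michael trapping of the 3-methylene intermediate (three-component sulfanylmethylation).

Step 12
Reactants: 19 4-hydroxy-3-[(phenylsulfanyl)methyl]furan-2(5H)-one
Product: 20 5-oxo-4-[(phenylsulfanyl)methyl]-2,5-dihydrofuran-3-yl trifluoromethanesulfonate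
Conditions: Tf2O (1.1 equiv), i-Pr2NEt, CH2Cl2, −78 °C
Reagents that add atoms: trifluoromethanesulfonic anhydride, O=S(=O)(OS(=O)(=O)C(F)(F)F)C(F)(F)F
Why: O-sulfonylation of the vinylogous acid gives the vinyl triflate.

Step 13
Reactants: 20 5-oxo-4-[(phenylsulfanyl)methyl]-2,5-dihydrofuran-3-yl trifluoromethanesulfonate
Product: 21 3-[(phenylsulfanyl)methyl]-4-(tributylstannyl)furan-2(5H)-one
Conditions: Bu3SnSnBu3 (1.2 equiv), Pd(PPh3)4 (5 mol %), LiCl (3 equiv), dioxane, 90 °C
Reagents that add atoms: hexabutylditin, CCCC[Sn](CCCC)(CCCC)[Sn](CCCC)(CCCC)CCCC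
Why: palladium-catalysed stannylation of a vinyl triflate with a ditin (oxidative addition, transmetalation, reductive elimination).

Step 14
Reactants: 22 methacrolein; 23 2,3-dibromopropene
Product: 24 5-bromo-2-methylhexa-1,5-dien-3-ol (racemic)
Conditions: indium powder (1.2 equiv), THF/H2O 1:1, rt
Reagents that add atoms: none
Why: Barbier-type indium-mediated 2-bromoallylation of an aldehyde; the carbinol center is oxidised in the next step.

Step 15
Reactants: 24 5-bromo-2-methylhexa-1,5-dien-3-ol
Product: 25 5-bromo-2-methylhexa-1,5-dien-3-one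
Conditions: Dess–Martin periodinane (1.2 equiv), NaHCO3, CH2Cl2, 0 °C
Reagents that add atoms: none
Why: neutral hypervalent-iodine oxidation that leaves the β,γ-alkene out of conjugation.

Step 16
Reactants: 25 5-bromo-2-methylhexa-1,5-dien-3-one
Product: 26 tert-butyl{[(3Z)-5-bromo-2-methylhexa-1,3,5-trien-3-yl]oxy}dimethylsilane
Conditions: TBSOTf (1.1 equiv), Et3N (1.5 equiv), CH2Cl2, −78 to 0 °C
Reagents that add atoms: tert-butyldimethylsilyl trifluoromethanesulfonate, CC(C)(C)[Si](C)(C)OS(=O)(=O)C(F)(F)F
Why: soft enolisation and O-silylation at the only enolisable position (the future C11) gives the Z silyl enol ether, which places the bromovinyl group on the outside of the s-cis diene.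

Step 17
Reactants: 26 tert-butyl{[(3Z)-5-bromo-2-methylhexa-1,3,5-trien-3-yl]oxy}dimethylsilane; 21 3-[(phenylsulfanyl)methyl]-4-(tributylstannyl)furan-2(5H)-one
Product: 27 4-[(3Z)-4-{[tert-butyl(dimethyl)silyl]oxy}-5-methylhexa-1,3,5-trien-2-yl]-3-[(phenylsulfanyl)methyl]furan-2(5H)-one
Conditions: Pd(PPh3)4 (5 mol %), Cu(O2CC4H3S) (copper thiophene-2-carboxylate, 1.5 equiv), NMP, rt
Reagents that add atoms: none
Why: Stille coupling of a vinyl bromide with a β-stannyl butenolide in the fluoride-free copper carboxylate variant, which preserves the silyl enol ether and joins C18 to C17.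

Step 18
Reactants: 15 2-(trimethylsilyl)ethyl 7-chloro-1,1,5a-trimethyl-3,8-dioxo-1,3,5a,6,7,8,9,9a-octahydro-2-benzoxepine-7-carboxylate; 27 4-[(3Z)-4-{[tert-butyl(dimethyl)silyl]oxy}-5-methylhexa-1,3,5-trien-2-yl]-3-[(phenylsulfanyl)methyl]furan-2(5H)-one
Product: 30 tricyclic C12-ketone Diels–Alder adduct (C9–C11 and C8–C14 bonds on the α face; ester on C8 β; C11/C13 epimers), via alkylidene keto ester 28 (not isolated), via silyl enol ether cycloadduct 29 (not isolated)
Conditions: 15, 27 (1.3 equiv), DBU (1.2 equiv), toluene, 0 to 50 °C; then 1 M HCl, THF, rt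
Reagents that add atoms: none
Why: DBU eliminates HCl across C8–C9 to unmask the doubly activated dienophile 28, which is trapped at once in a Diels–Alder reaction with the 2-silyloxy diene 27 (normal regiochemistry: nucleophilic terminus C11 to C9, C14 to C8) from the face opposite the axial C10 methyl, so that C9 receives C11 on the α face (H9 syn to the methyl) and C8 carries C14 α and the ester β; C11 and C13 remain epimerisable through the C12 enol once the silyl enol ether is hydrolysed.

Step 19
Reactants: 30 tricyclic C12-ketone Diels–Alder adduct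
Product: 33 7-oxo derivative of the target (complete cage; C7 ketone), via keto acid 31 (not isolated), via methylene lactone 32 (not isolated)
Conditions: Bu4NF (1.2 equiv), THF, 0 °C to rt; then DBU (2 equiv), 40 °C
Reagents that add atoms: none
Why: fluoride removes the 2-(trimethylsilyl)ethyl group and the β-keto carboxylate loses CO2 to give the C8 enolate regiospecifically, which closes the cyclopentane by 5-(enolexo)-exo-trig Michael addition to C17 of the butenolide and expels thiolate (conjugate addition–β-elimination, as with 2-(halomethyl)acrylates), the tether from the α-oriented C11 forcing C17 onto the α face of C8 and C14 to the β face (only the C11 epimer with its side chain syn to C8 can close, and the epimers equilibrate through the C12 enol), after which DBU forms the only enolate still open to C12 (at C13, C11 now being a bridgehead) and this closes the last ring by 6-(enolexo)-endo-trig Michael addition to C15 of the new α-methylene lactone, with C13, C16 and C17 taking the only configurations the cage allows.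

Step 20
Reactants: 33 7-oxo derivative of the target
Product: 34 C7 tosylhydrazone of 33
Conditions: TsNHNH2 (1.5 equiv), pyridinium p-toluenesulfonate (cat.), EtOH, 70 °C
Reagents that add atoms: p-toluenesulfonyl hydrazide, Cc1ccc(S(=O)(=O)NN)cc1
Why: hydrazone condensation at C7, the only ketone with an unhindered methylene neighbour, while the cage ketone C12 (between quaternary C13 and bridgehead C11) is too hindered to condense; no stereocenter changes.

Step 21
Reactants: 34 C7 tosylhydrazone of 33
Product: 35 target CNP0136584.3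
Conditions: catecholborane (3 equiv), CHCl3, 0 °C; then NaOAc·3H2O, 60 °C
Reagents that add atoms: none
Why: Kabalka variant of the Caglioti reduction (hydride addition to C=N, loss of sulfinate, loss of N2 from the diazene) converts C7 to CH2 under conditions that spare both lactones, the enoate and the exocyclic alkene.

**Compound list**

1 | 2,2-dimethylbut-3-en-1-ol | C=CC(C)(C)CO | starting material
2 | acryloyl chloride | C=CC(=O)Cl | starting material
3 | 2,2-dimethylbut-3-en-1-yl prop-2-enoate | C=CC(=O)OCC(C)(C)C=C | intermediate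
4 | 5,5-dimethyl-5,6-dihydro-2H-pyran-2-one | O=C1C=CC(C)(C)CO1 | intermediate
5 | isopropenylboronic acid pinacol ester (4,4,5,5-tetramethyl-2-(prop-1-en-2-yl)-1,3,2-dioxaborolane) | C=C(C)B1OC(C)(C)C(C)(C)O1 | starting material
6 | (4R)-5,5-dimethyl-4-(prop-1-en-2-yl)oxan-2-one | O=C1C[C@H](C(C)=C)C(C)(C)CO1 | intermediate
7 | 2-(trimethylsilyl)ethyl acetate | CC(=O)OCC[Si](C)(C)C | starting material
8 | 2-(trimethylsilyl)ethyl (5R)-7-hydroxy-6,6-dimethyl-3-oxo-5-(prop-1-en-2-yl)heptanoate | C[Si](C)(C)CCOC(=O)CC(=O)C[C@H](C(C)=C)C(C)(C)CO | intermediate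
9 | 2-(trimethylsilyl)ethyl (5R)-6,6-dimethyl-3,7-dioxo-5-(prop-1-en-2-yl)heptanoate | C[Si](C)(C)CCOC(=O)CC(=O)C[C@H](C(C)=C)C(C)(C)C=O | intermediate
10 | ethynylmagnesium bromide | C#C[Mg]Br | starting material
11 | 2-(trimethylsilyl)ethyl (5R)-7-hydroxy-6,6-dimethyl-3-oxo-5-(prop-1-en-2-yl)non-8-ynoate (C7 epimers) | C[Si](C)(C)CCOC(=O)CC(=O)C[C@H](C(C)=C)C(C)(C)C(O)C#C | intermediate
12 | 2-(trimethylsilyl)ethyl (5R)-2-chloro-7-hydroxy-6,6-dimethyl-3-oxo-5-(prop-1-en-2-yl)non-8-ynoate (C2 and C7 epimers) | C[Si](C)(C)CCOC(=O)C(Cl)C(=O)C[C@H](C(C)=C)C(C)(C)C(O)C#C | intermediate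
13 | 2-(trimethylsilyl)ethyl (5R)-2-chloro-6,6-dimethyl-3,7-dioxo-5-(prop-1-en-2-yl)non-8-ynoate (C2 epimers) | C[Si](C)(C)CCOC(=O)C(Cl)C(=O)C[C@H](C(C)=C)C(C)(C)C(=O)C#C | intermediate
14 | 2-(trimethylsilyl)ethyl 2-chloro-5,5,8a-trimethyl-3,6-dioxo-1,2,3,4,4a,5,6,8a-octahydronaphthalene-2-carboxylate (trans-fused, 4a-H anti to 8a-CH3; C2 epimers) | O=C1C=C[C@]2(C)CC(Cl)(C(=O)OCC[Si](C)(C)C)C(=O)C[C@H]2C1(C)C | intermediate
15 | 2-(trimethylsilyl)ethyl 7-chloro-1,1,5a-trimethyl-3,8-dioxo-1,3,5a,6,7,8,9,9a-octahydro-2-benzoxepine-7-carboxylate (trans-fused; C7 epimers) | O=C1C=C[C@]2(C)CC(Cl)(C(=O)OCC[Si](C)(C)C)C(=O)C[C@H]2C(C)(C)O1 | intermediate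
16 | tetronic acid (4-hydroxyfuran-2(5H)-one) | O=C1C=C(O)CO1 | starting material
17 | formaldehyde (used as paraformaldehyde) | C=O | starting material
18 | thiophenol | Sc1ccccc1 | starting material
19 | 4-hydroxy-3-[(phenylsulfanyl)methyl]furan-2(5H)-one | O=C1OCC(O)=C1CSc1ccccc1 | intermediate
20 | 5-oxo-4-[(phenylsulfanyl)methyl]-2,5-dihydrofuran-3-yl trifluoromethanesulfonate | O=C1OCC(OS(=O)(=O)C(F)(F)F)=C1CSc1ccccc1 | intermediate
21 | 3-[(phenylsulfanyl)methyl]-4-(tributylstannyl)furan-2(5H)-one | O=C1OCC([Sn](CCCC)(CCCC)CCCC)=C1CSc1ccccc1 | intermediate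
22 | methacrolein | C=C(C)C=O | starting material
23 | 2,3-dibromopropene | C=C(Br)CBr | starting material
24 | 5-bromo-2-methylhexa-1,5-dien-3-ol (racemic) | C=C(Br)CC(O)C(C)=C | intermediate
25 | 5-bromo-2-methylhexa-1,5-dien-3-one | C=C(Br)CC(=O)C(C)=C | intermediate
26 | tert-butyl{[(3Z)-5-bromo-2-methylhexa-1,3,5-trien-3-yl]oxy}dimethylsilane | C=C(Br)/C=C(\O[Si](C)(C)C(C)(C)C)C(C)=C | intermediate
27 | 4-[(3Z)-4-{[tert-butyl(dimethyl)silyl]oxy}-5-methylhexa-1,3,5-trien-2-yl]-3-[(phenylsulfanyl)methyl]furan-2(5H)-one | C=C(C1=C(CSc2ccccc2)C(=O)OC1)/C=C(\O[Si](C)(C)C(C)(C)C)C(C)=C | intermediate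
28 | 2-(trimethylsilyl)ethyl 1,1,5a-trimethyl-3,8-dioxo-1,3,5a,8,9,9a-hexahydro-2-benzoxepine-7-carboxylate (alkylidene keto ester, C8=C9; trans-fused) | O=C1C=C[C@]2(C)C=C(C(=O)OCC[Si](C)(C)C)C(=O)C[C@H]2C(C)(C)O1 | intermediate
29 | Diels–Alder cycloadduct of 28 and 27 with C12 as its tert-butyldimethylsilyl enol ether (C12=C13); C9–C11 and C8–C14 bonds α, ester on C8 β, 1-(butenolidyl)vinyl group on C11 | O=C1C=C[C@]2(C)[C@@H]3C(C(=C)C4=C(CSc5ccccc5)C(=O)OC4)C(O[Si](C)(C)C(C)(C)C)=C(C)C[C@]3(C(=O)OCC[Si](C)(C)C)C(=O)C[C@H]2C(C)(C)O1 | intermediate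
30 | C12 ketone from 29: tricyclic keto lactone with C7 and C12 ketones, CO2CH2CH2SiMe3 on C8 (β), C14 on C8 (α), C11 on C9 (α), methyl on C13, 1-{5-oxo-4-[(phenylsulfanyl)methyl]-2,5-dihydrofuran-3-yl}vinyl on C11 (C11/C13 epimers) | O=C1C=C[C@]2(C)[C@@H]3C(C(=C)C4=C(CSc5ccccc5)C(=O)OC4)C(=O)C(C)C[C@]3(C(=O)OCC[Si](C)(C)C)C(=O)C[C@H]2C(C)(C)O1 | intermediate
31 | C8 carboxylic acid corresponding to 30 (β-keto acid) | O=C1C=C[C@]2(C)[C@@H]3C(C(=C)C4=C(CSc5ccccc5)C(=O)OC4)C(=O)C(C)C[C@]3(C(=O)O)C(=O)C[C@H]2C(C)(C)O1 | intermediate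
32 | pentacyclic α-methylene lactone: C8–C17 bond closed (cyclopentane C8–C9–C11–C18–C17 with exocyclic CH2 on C18), spiro α-methylene-γ-butyrolactone at C17, C13 still CH(CH3), C7 and C12 ketones | C=C1[C@@H]2C(=O)C(C)C[C@]3(C(=O)C[C@H]4C(C)(C)OC(=O)C=C[C@]4(C)[C@H]23)[C@@]15COC(=O)C5=C | intermediate
33 | 7-oxo derivative of the target (complete cage and ring-A lactone; C7 ketone) | C=C1[C@@H]2C(=O)[C@]3(C)C[C@@H]4C(=O)OC[C@]14[C@@]1(C(=O)C[C@H]4C(C)(C)OC(=O)C=C[C@]4(C)[C@H]21)C3 | intermediate
34 | C7 p-toluenesulfonylhydrazone of 33 | C=C1[C@@H]2C(=O)[C@]3(C)C[C@@H]4C(=O)OC[C@]14[C@@]1(C(=NNS(=O)(=O)c5ccc(C)cc5)C[C@H]4C(C)(C)OC(=O)C=C[C@]4(C)[C@H]21)C3 | intermediate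
35 | CNP0136584.3 | C=C1[C@@H]2C(=O)[C@]3(C)C[C@@H]4C(=O)OC[C@]14[C@@]1(CC[C@H]4C(C)(C)OC(=O)C=C[C@]4(C)[C@H]21)C3 | target

**Step count**

Total steps: 21. Longest linear sequence: 14 (steps 1–10 and 18–21).

**Steps most likely to fail**

1. Step 9. The tertiary C10 radical may be oxidised or reduced before it reaches the ynone, the ynone may be consumed by conjugate addition of solvent, or the second closure may give poor ring-fusion control. Fallback with known chemistry, setting out from 9: vinylmagnesium bromide gives the allylic alcohol 2-(trimethylsilyl)ethyl (5R)-7-hydroxy-6,6-dimethyl-3-oxo-5-(prop-1-en-2-yl)non-8-enoate F1, and N-chlorosuccinimide gives its 2-chloro derivative F2. Mn(OAc)3/Cu(OAc)2 in AcOH (Snider monocyclisation with oxidative termination) closes ring B to the methylenecyclohexanone 2-(trimethylsilyl)ethyl 1-chloro-4-(3-hydroxy-2-methylpent-4-en-2-yl)-5-methylidene-2-oxocyclohexane-1-carboxylate F3, and Dess–Martin oxidation gives the vinyl ketone 2-(trimethylsilyl)ethyl 1-chloro-4-(2-methyl-3-oxopent-4-en-2-yl)-5-methylidene-2-oxocyclohexane-1-carboxylate F4. Hydrogen-atom-transfer radical conjugate addition (Fe(acac)3, PhSiH3, EtOH) then closes ring A at C1–C10 to the saturated diketone 2-(trimethylsilyl)ethyl 2-chloro-5,5,8a-trimethyl-3,6-dioxodecahydronaphthalene-2-carboxylate F5, and IBX dehydrogenation of the ring-A ketone returns to the route at 14.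

2. Step 19. The C8 enolate may be protonated before it cyclises, or enolate equilibration may move the exocyclic C18 alkene into conjugation before the first Michael closure. Fallback, setting out from 30: Bu4NF in the presence of allyl bromide at 0 °C converts the silylethyl ester through its tetrabutylammonium carboxylate into the allyl ester analogue of 30 F6. Pd(PPh3)4 in THF then generates the C8 palladium enolate by decarboxylation under neutral conditions (Tsuji-type decarboxylative intramolecular Michael addition), with the released thiolate captured as allyl phenyl sulfide. This gives isolated 32, where the fallback rejoins the route; DBU takes 32 on to 33.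

3. Step 3. Rhodium insertion at the β-carbon next to the quaternary centre may be slow or poorly enantioselective. Fallback, setting out from 4: copper-catalysed conjugate addition of isopropenylmagnesium bromide (CuBr·SMe2, Me3SiCl, THF, −78 °C) gives racemic 5,5-dimethyl-4-(prop-1-en-2-yl)oxan-2-one F7. Aminolysis with (S)-1-phenylethylamine (AlMe3) gives diastereomeric hydroxy amides; the diastereomer (3R)-5-hydroxy-4,4-dimethyl-N-[(1S)-1-phenylethyl]-3-(prop-1-en-2-yl)pentanamide F8 is separated by chromatography and relactonised with aqueous acid to return to the route at 6.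

**Further compounds**

F1 | step 9 | 2-(trimethylsilyl)ethyl (5R)-7-hydroxy-6,6-dimethyl-3-oxo-5-(prop-1-en-2-yl)non-8-enoate | C[Si](C)(C)CCOC(=O)CC(=O)C[C@H](C(C)=C)C(C)(C)C(O)C=C
F2 | step 9 | 2-(trimethylsilyl)ethyl (5R)-2-chloro-7-hydroxy-6,6-dimethyl-3-oxo-5-(prop-1-en-2-yl)non-8-enoate | C[Si](C)(C)CCOC(=O)C(Cl)C(=O)C[C@H](C(C)=C)C(C)(C)C(O)C=C
F3 | step 9 | 2-(trimethylsilyl)ethyl 1-chloro-4-(3-hydroxy-2-methylpent-4-en-2-yl)-5-methylidene-2-oxocyclohexane-1-carboxylate | C[Si](C)(C)CCOC(=O)C1(Cl)CC(=C)[C@H](C(C)(C)C(O)C=C)CC1=O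
F4 | step 9 | 2-(trimethylsilyl)ethyl 1-chloro-4-(2-methyl-3-oxopent-4-en-2-yl)-5-methylidene-2-oxocyclohexane-1-carboxylate | C[Si](C)(C)CCOC(=O)C1(Cl)CC(=C)[C@H](C(C)(C)C(=O)C=C)CC1=O
F5 | step 9 | 2-(trimethylsilyl)ethyl 2-chloro-5,5,8a-trimethyl-3,6-dioxodecahydronaphthalene-2-carboxylate (trans-fused) | O=C1CC[C@]2(C)CC(Cl)(C(=O)OCC[Si](C)(C)C)C(=O)C[C@H]2C1(C)C
F6 | step 19 | allyl ester analogue of 30 | O=C1C=C[C@]2(C)[C@@H]3C(C(=C)C4=C(CSc5ccccc5)C(=O)OC4)C(=O)C(C)C[C@]3(C(=O)OCC=C)C(=O)C[C@H]2C(C)(C)O1
F7 | step 3 | racemic 5,5-dimethyl-4-(prop-1-en-2-yl)oxan-2-one | O=C1CC(C(C)=C)C(C)(C)CO1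
F8 | step 3 | (3R)-5-hydroxy-4,4-dimethyl-N-[(1S)-1-phenylethyl]-3-(prop-1-en-2-yl)pentanamide | C[C@H](NC(=O)C[C@H](C(C)=C)C(C)(C)CO)c1ccccc1
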